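A direct plan would buy the decalin as (−)-abietic acid A1 and cut ring C of A1 back oxidatively to C13.
It would then oxygenate C6 by a carboxylate-directed C–H lactonisation to lactone A2 and regrow the chain to the (13E,16S)-butenolide A3.
It would finish with a singlet-oxygen ene reaction at the C13=C14 alkene of A3.
Weakest would be the C–H lactonisation: two γ-methylenes (C2 and C6) and a free tertiary alcohol would compete, without close precedent.
Next, the excision and regrowth of the chain carbons (cleavage, Baeyer–Villiger, saponification, reduction) would add length without adding complexity.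
Last, the closing photooxygenation would have no facial control at C13 and a competing regiochemistry, so most late material would be lost.

Ring B carries a C6/C8 1,3-diol beside the quaternary C10, and this is exploited by cutting ring B at C9–C10 and C6–C7. A C6 carbinol, set by CBS reduction in a ring A 1,5-dien-3-ol, would be spent in an anionic oxy-Cope rearrangement: one chair transition state forms C9–C10, creates C10 and C9, and unmasks a C6 aldehyde and a C8 isopropenyl group. These would reclose ring B in a Prins reaction ended by the side-chain ketone, which returns oxygen to C6 and puts it on C8. No C–H oxidation or degradation is needed, and C13 would be set by Sharpless epoxidation and invertive perhydrolysis, not by an unselective ene reaction.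

Key step: step 11

Numbering: labdane locants are used throughout (C17, C19 and C20 are the methyls on C8, C4 and C10; C18 is the ester carbon; in the labdane names of 21–28 C16 is the methyl on C13). Only in 32–35, F5, F6 and A3 is the chain counted on from C9 as C11–C16, so that C13 bears the peroxide or the methyl and C16 is the lactone carbinol carbon. α is the face opposite the C10 methyl.
Assumption: the L-valine tert-butyl ester enamine is taken to give the (R)-keto ester 3 under the conditions of step 1; if the sense were opposite, the D-valine ester would be used.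

Step 1
Reactants: 1 methyl 2-oxocyclohexane-1-carboxylate
Product: 3 methyl (1R)-1-methyl-2-oxocyclohexane-1-carboxylate, via valine enamine 2 (not isolated)
Conditions: L-valine tert-butyl ester, BF3·OEt2 (cat.), benzene, reflux (−H2O); LiN(iPr)2, toluene/HMPA, −78 °C; MeI; aq. citric acid
Reagents that add atoms: iodomethane, CI
Why: Asymmetric alkylation of the lithiated chiral enamine of a β-keto ester, in which the chelated valine ester shields one face so that iodomethane sets the C4 quaternary centre before hydrolysis returns the auxiliary.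

Step 2
Reactants: 3 methyl (1R)-1-methyl-2-oxocyclohexane-1-carboxylate
Product: 4 methyl (1R)-1,3-dimethyl-2-oxocyclohexane-1-carboxylate (both C3 epimers)
Conditions: LiN(iPr)2, THF, −78 °C; MeI, DMPU, −78 → 0 °C
Reagents that add atoms: iodomethane, CI
Why: Kinetic enolate alkylation at the only enolisable position introduces the later C10 methyl, and the new centre need not be controlled because it becomes trigonal in the next step.

Step 3
Reactants: 4 methyl (1R)-1,3-dimethyl-2-oxocyclohexane-1-carboxylate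
Product: 5 methyl (1R)-1,3-dimethyl-2-(trifluoromethanesulfonyloxy)cyclohex-2-ene-1-carboxylate
Conditions: KN(SiMe3)2, THF, −78 → 0 °C; PhNTf2
Reagents that add atoms: N-phenylbis(trifluoromethanesulfonimide), O=S(=O)(N(c1ccccc1)S(=O)(=O)C(F)(F)F)C(F)(F)F
Why: Enol triflate formation, in which the ketone can enolise only towards the methyl-bearing carbon, so O-sulfonylation fixes the tetrasubstituted C5=C10 alkene.

Step 4
Reactants: 5 methyl (1R)-1,3-dimethyl-2-(trifluoromethanesulfonyloxy)cyclohex-2-ene-1-carboxylate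
Product: 6 methyl (1R)-2-formyl-1,3-dimethylcyclohex-2-ene-1-carboxylate
Conditions: Pd(PPh3)4 (5 mol%), LiCl, CO (3 atm), Bu3SnH (slow addition), THF, 50 °C
Reagents that add atoms: carbon monoxide, [C-]#[O+]
Why: Palladium-catalysed reductive carbonylation (formylation) of the enol triflate by oxidative addition to zerovalent palladium, CO insertion and hydride transfer from Bu3SnH, slow addition of the hydride suppressing direct reduction.

Step 5
Reactants: 7 6-methylhept-5-en-2-one
Product: 8 2-methyl-2-(4-methylpent-3-en-1-yl)-1,3-dioxolane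
Conditions: ethylene glycol, p-TsOH (cat.), benzene, reflux (Dean–Stark)
Reagents that add atoms: ethane-1,2-diol, OCCO
Why: Acid-catalysed ketalisation with azeotropic removal of water masks the methyl ketone, the later C13, through the organobarium, hydride and potassium hydride steps.

Step 6
Reactants: 8 2-methyl-2-(4-methylpent-3-en-1-yl)-1,3-dioxolane
Product: 9 (2E)-2-methyl-5-(2-methyl-1,3-dioxolan-2-yl)pent-2-en-1-ol
Conditions: SeO2 (cat.), t-BuOOH, salicylic acid (cat.), CH2Cl2, rt
Reagents that add atoms: selenium dioxide, O=[Se]=O (oxygen carrier); tert-butyl hydroperoxide, CC(C)(C)OO (terminal oxidant)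
Why: Selenium dioxide allylic oxidation (ene reaction then [2,3]-sigmatropic shift) is selective for the (E)-methyl of a trisubstituted alkene, which fixes the alkene geometry that is later carried into the rearrangement.

Step 7
Reactants: 9 (2E)-2-methyl-5-(2-methyl-1,3-dioxolan-2-yl)pent-2-en-1-ol
Product: 10 2-[(3E)-5-chloro-4-methylpent-3-en-1-yl]-2-methyl-1,3-dioxolane
Conditions: MsCl, LiCl, 2,4,6-collidine, DMF, 0 °C
Reagents that add atoms: lithium chloride, [Li+].[Cl-]
Why: Mesylation and in situ SN2 displacement by chloride give the primary allylic chloride without allylic transposition or loss of the E geometry.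

Step 8
Reactants: 6 methyl (1R)-2-formyl-1,3-dimethylcyclohex-2-ene-1-carboxylate; 10 2-[(3E)-5-chloro-4-methylpent-3-en-1-yl]-2-methyl-1,3-dioxolane
Product: 12 methyl (1R)-2-[(3E)-1-hydroxy-3-methyl-6-(2-methyl-1,3-dioxolan-2-yl)hex-3-en-1-yl]-1,3-dimethylcyclohex-2-ene-1-carboxylate (both carbinol epimers), via allylbarium chloride 11 (not isolated)
Conditions: BaI2, lithium biphenylide (2 equiv), THF, rt (activated barium); 10, −78 °C; 6, −78 °C; AcOH, −78 °C; crude product used at once
Reagents that add atoms: none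
Why: Allylic barium reagents add to aldehydes through their unsubstituted (α) carbon with retention of alkene geometry, so the C6–C7 bond forms with the E-alkene intact and gives the linear homoallylic alcohol, the carbinol centre being left uncontrolled here.

Step 9
Reactants: 12 methyl (1R)-2-[(3E)-1-hydroxy-3-methyl-6-(2-methyl-1,3-dioxolan-2-yl)hex-3-en-1-yl]-1,3-dimethylcyclohex-2-ene-1-carboxylate
Product: 13 methyl (1R)-1,3-dimethyl-2-[(3E)-3-methyl-6-(2-methyl-1,3-dioxolan-2-yl)hex-3-enoyl]cyclohex-2-ene-1-carboxylate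
Conditions: Dess–Martin periodinane, pyridine, CH2Cl2, 0 °C
Reagents that add atoms: none
Why: Dess–Martin oxidation under buffered, non-basic conditions gives the ketone without moving the β,γ-alkene into conjugation.

Step 10
Reactants: 13 methyl (1R)-1,3-dimethyl-2-[(3E)-3-methyl-6-(2-methyl-1,3-dioxolan-2-yl)hex-3-enoyl]cyclohex-2-ene-1-carboxylate
Product: 14 methyl (1R)-2-[(1S,3E)-1-hydroxy-3-methyl-6-(2-methyl-1,3-dioxolan-2-yl)hex-3-en-1-yl]-1,3-dimethylcyclohex-2-ene-1-carboxylate
Conditions: (R)-2-methyl-CBS-oxazaborolidine (20 mol%), catecholborane, toluene, −78 °C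
Reagents that add atoms: none
Why: Corey–Bakshi–Shibata reduction in which the 2,6-disubstituted cyclohexenyl group is the large and the CH2 group the small substituent, so the (R)-catalyst should give the (S)-carbinol at C6 under catalyst control.

Step 11
Reactants: 14 methyl (1R)-2-[(1S,3E)-1-hydroxy-3-methyl-6-(2-methyl-1,3-dioxolan-2-yl)hex-3-en-1-yl]-1,3-dimethylcyclohex-2-ene-1-carboxylate
Product: 18 (1R,2R,3R)-2-formyl-1,3-dimethyl-3-[(3S)-2-methyl-5-(2-methyl-1,3-dioxolan-2-yl)pent-1-en-3-yl]cyclohexane-1-carboxylic acid, via potassium hydroxy carboxylate 15 (not isolated), via dipotassium alkoxide carboxylate 16 (not isolated), via dipotassium enolate carboxylate 17 (not isolated)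
Conditions: KOH (1.2 equiv), MeOH/H2O, 45 °C; evaporate, azeotrope (toluene); KH (1.5 equiv), 18-crown-6, THF, 0 → 50 °C; AcOH, −78 °C
Reagents that add atoms: potassium hydroxide, [K+].[OH-]
Why: Hydroxide first cleaves the hindered ester through the neighbouring hydroxyl (transient lactone), so that no ester is left to acylate the alkoxide, and the potassium alkoxide then undergoes an anionic oxy-Cope ([3,3]-sigmatropic) rearrangement, the known reaction of 1-cyclohexenyl 1,5-dien-3-ols that amounts to a conjugate allylation. No ring is closed: the C9–C10 bond forms and the C6–C7 bond breaks, which gives the C10 quaternary centre, C9, an aldehyde enolate at C5=C6 and the isopropenyl group on C8. The chair transition state is favoured because the substituents on the two central carbons (C4 on C5 and the methyl on C8) would eclipse in a boat, and in it the C6 hydrogen must lie inside, syn to the C10 methyl (1,3-allylic strain), with the oxyanion outside, so the (S)-carbinol sends C9 to the α face of C10, anti to the C4 methyl. The E-alkene places C11 equatorial, which sets C9 relative to C10. C5 is set when the enolate is protonated from the α face, anti to the two flanking β-methyl groups. The step needs the rearrangement to outrun fragmentation of the alkoxide (retro-allylation), which the crown-ether-separated potassium alkoxide and the carbinol held perpendicular by its two ortho substituents should secure.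

Step 12
Reactants: 18 (1R,2R,3R)-2-formyl-1,3-dimethyl-3-[(3S)-2-methyl-5-(2-methyl-1,3-dioxolan-2-yl)pent-1-en-3-yl]cyclohexane-1-carboxylic acid
Product: 19 methyl (1R,2R,3R)-2-formyl-1,3-dimethyl-3-[(3S)-2-methyl-5-(2-methyl-1,3-dioxolan-2-yl)pent-1-en-3-yl]cyclohexane-1-carboxylate
Conditions: Me3SiCHN2, toluene/MeOH, 0 °C
Reagents that add atoms: (trimethylsilyl)diazomethane, C[Si](C)(C)C=[N+]=[N-]
Why: Diazoalkane esterification of the acid, which reacts through its open form, proceeds under neutral conditions and leaves the epimerisable C5 centre untouched.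

Step 13
Reactants: 19 methyl (1R,2R,3R)-2-formyl-1,3-dimethyl-3-[(3S)-2-methyl-5-(2-methyl-1,3-dioxolan-2-yl)pent-1-en-3-yl]cyclohexane-1-carboxylate
Product: 21 methyl 6α,8α-dihydroxy-13-oxo-14,15-dinorlabdan-18-oate, via keto aldehyde 20 (not isolated)
Conditions: PPTS, acetone/H2O, 40 °C; concentrate; BF3·OEt2 (1.1 equiv), CH2Cl2, −78 → −40 °C; aq. NaHCO3
Reagents that add atoms: water, O
Why: After acetal hydrolysis a Lewis-acid Prins cyclisation closes ring B, the isopropenyl CH2 attacking the activated aldehyde in a chair (6-endo, C6–C7 bond) with the complexed oxygen equatorial (6α), and the tertiary C8 cation is captured on its α face (anti addition) by the side-chain ketone oxygen as a six-membered oxocarbenium ion that water opens to the 8α-hydroxy ketone.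

Step 14
Reactants: 21 methyl 6α,8α-dihydroxy-13-oxo-14,15-dinorlabdan-18-oate
Product: 22 methyl 13-oxo-6α,8α-bis(triethylsilyloxy)-14,15-dinorlabdan-18-oate
Conditions: Et3SiOTf (3 equiv), 2,6-lutidine, CH2Cl2, −78 → 0 °C
Reagents that add atoms: triethylsilyl trifluoromethanesulfonate, CC[Si](CC)(CC)OS(=O)(=O)C(F)(F)F
Why: Silyl triflate silylation caps the secondary 6α-hydroxyl, which could lactonise onto C18 under base, and the tertiary 8α-hydroxyl, which would otherwise attack C13 when the epoxide is opened.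

Step 15
Reactants: 22 methyl 13-oxo-6α,8α-bis(triethylsilyloxy)-14,15-dinorlabdan-18-oate
Product: 23 15-ethyl 18-methyl (13E)-6α,8α-bis(triethylsilyloxy)labd-13-ene-15,18-dioate
Conditions: (EtO)2P(O)CH2CO2Et, NaH, THF, 0 °C → reflux; minor Z isomer removed by chromatography
Reagents that add atoms: triethyl phosphonoacetate, CCOC(=O)CP(=O)(OCC)OCC
Why: Horner–Wadsworth–Emmons olefination of the methyl ketone should favour the (13E)-enoate and adds C14 and a temporary C15.

Step 16
Reactants: 23 15-ethyl 18-methyl (13E)-6α,8α-bis(triethylsilyloxy)labd-13-ene-15,18-dioate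
Product: 24 methyl (13E)-15-hydroxy-6α,8α-bis(triethylsilyloxy)labd-13-en-18-oate
Conditions: iBu2AlH (2.2 equiv), CH2Cl2, −78 °C; aq. potassium sodium tartrate
Reagents that add atoms: none
Why: Hydride reduction of the unhindered conjugated ester to the allylic alcohol, the neopentyl C18 methyl ester next to the silyl ether being left at −78 °C.

Step 17
Reactants: 24 methyl (13E)-15-hydroxy-6α,8α-bis(triethylsilyloxy)labd-13-en-18-oate
Product: 25 methyl (13S,14S)-13,14-epoxy-15-hydroxy-6α,8α-bis(triethylsilyloxy)labdan-18-oate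
Conditions: Ti(OiPr)4 (10 mol%), L-(+)-diethyl tartrate (12 mol%), t-BuOOH, 4 Å molecular sieves, CH2Cl2, −20 °C
Reagents that add atoms: tert-butyl hydroperoxide, CC(C)(C)OO
Why: Sharpless asymmetric epoxidation, in which the tartrate complex of tetravalent titanium delivers oxygen to one face of the E-allylic alcohol and with L-(+)-tartrate should give the (13S,14S)-epoxide by reagent control.

Step 18
Reactants: 25 methyl (13S,14S)-13,14-epoxy-15-hydroxy-6α,8α-bis(triethylsilyloxy)labdan-18-oate
Product: 26 methyl (13R,14S)-13-hydroperoxy-14,15-dihydroxy-6α,8α-bis(triethylsilyloxy)labdan-18-oate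
Conditions: anhydrous H2O2 in Et2O (excess), phosphomolybdic acid H3PMo12O40 (2 mol%), rt
Reagents that add atoms: hydrogen peroxide, OO
Why: Acid-catalysed perhydrolysis of the epoxide, in which hydrogen peroxide opens the trisubstituted epoxide at the tertiary carbon with inversion (borderline SN2), so the (13S)-epoxide should give the (13R)-hydroperoxide.

Step 19
Reactants: 26 methyl (13R,14S)-13-hydroperoxy-14,15-dihydroxy-6α,8α-bis(triethylsilyloxy)labdan-18-oate
Product: 28 methyl (13R)-13-[(2-methoxypropan-2-yl)peroxy]-14-oxo-6α,8α-bis(triethylsilyloxy)-15-norlabdan-18-oate, via hydroperoxy aldehyde 27 (not isolated)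
Conditions: NaIO4, THF/pH 7 buffer (NaH2PO4/Na2HPO4), 0 °C; extract, dry; 2-methoxypropene, PPTS (cat.), CH2Cl2, 0 °C
Reagents that add atoms: 2-methoxypropene, COC(C)=C
Why: Periodate glycol cleavage removes C15 and leaves C14 as the aldehyde, and the labile α-hydroperoxy aldehyde is capped at once as its peroxyketal, C13 being quaternary and unable to epimerise.

Step 20
Reactants: 29 5-hydroxy-4-methylfuran-2(5H)-one
Product: 30 methyl (2Z)-3-methyl-4-oxobut-2-enoate
Conditions: Me3SiCHN2 (1.0 equiv), toluene/MeOH, 0 °C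
Reagents that add atoms: (trimethylsilyl)diazomethane, C[Si](C)(C)C=[N+]=[N-]
Why: Diazoalkane O-methylation of the ring-opened carboxylic acid tautomer of the hydroxybutenolide gives the formyl ester with the Z geometry fixed by the ring.

Step 21
Reactants: 30 methyl (2Z)-3-methyl-4-oxobut-2-enoate
Product: 31 methyl (2Z)-5-(dimethoxyphosphoryl)-3-methyl-4-oxopent-2-enoate
Conditions: dimethyl (diazomethyl)phosphonate, SnCl2 (10 mol%), CH2Cl2, rt
Reagents that add atoms: dimethyl (diazomethyl)phosphonate, COP(=O)(OC)C=[N+]=[N-]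
Why: Roskamp homologation, in which SnCl2 promotes addition of the diazo carbon to the aldehyde and a 1,2-hydride shift with loss of N2, gives the β-keto phosphonate without an alcohol stage that would lactonise.

Step 22
Reactants: 28 methyl (13R)-13-[(2-methoxypropan-2-yl)peroxy]-14-oxo-6α,8α-bis(triethylsilyloxy)-15-norlabdan-18-oate; 31 methyl (2Z)-5-(dimethoxyphosphoryl)-3-methyl-4-oxopent-2-enoate
Product: 32 (13R,14E)-dienone ester: C18 methyl ester with 6α,8α-bis(triethylsilyloxy) groups and the C9 chain CH2CH2C(CH3)[OOC(CH3)2OCH3]CH=CHC(=O)C(CH3)=CHCO2CH3 ending in the (Z)-enoate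
Conditions: Ba(OH)2 (activated), THF/H2O 40:1, rt
Reagents that add atoms: none
Why: Horner–Wadsworth–Emmons olefination of the β-keto phosphonate under mild barium hydroxide conditions should give the (14E)-enone, the aldehyde having no α-hydrogen and the peroxyketal tolerating the weak base.

Step 23
Reactants: 32 (13R,14E)-dienone ester
Product: 34 bis(triethylsilyl) ether 2-methoxyprop-2-yl peroxide of the target, via hydroxy enoate 33 (not isolated)
Conditions: (R)-2-methyl-CBS-oxazaborolidine (1 equiv), catecholborane, toluene/CH2Cl2, −78 °C; pH 7 work-up, rt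
Reagents that add atoms: none
Why: Corey–Bakshi–Shibata 1,2-reduction in which the α-methyl-branched (Z)-alkenyl group acts as the large substituent should give the (16S)-carbinol, and the (Z)-γ-hydroxy enoate then closes to the butenolide with loss of methanol.

Step 24
Reactants: 34 bis(triethylsilyl) ether 2-methoxyprop-2-yl peroxide of the target
Product: 35 target, methyl (13R,14E,16S)-6α,8α-dihydroxy-13-hydroperoxy ester with the 4-methylbutenolide at C16
Conditions: HF (48% aq.), MeCN, 0 °C
Reagents that add atoms: none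
Why: Acidic desilylation removes both triethylsilyl ethers and hydrolyses the peroxyketal to the free hydroperoxide without touching a stereocentre.

Compound list

1 | methyl 2-oxocyclohexane-1-carboxylate | COC(=O)C1CCCCC1=O | starting material
2 | methyl 2-{[(2S)-1-tert-butoxy-3-methyl-1-oxobutan-2-yl]amino}cyclohex-1-ene-1-carboxylate (valine enamine) | COC(=O)C1=C(N[C@@H](C(C)C)C(=O)OC(C)(C)C)CCCC1 | intermediate
3 | methyl (1R)-1-methyl-2-oxocyclohexane-1-carboxylate | COC(=O)[C@]1(C)CCCCC1=O | intermediate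
4 | methyl (1R)-1,3-dimethyl-2-oxocyclohexane-1-carboxylate (both C3 epimers) | COC(=O)[C@]1(C)CCCC(C)C1=O | intermediate
5 | methyl (1R)-1,3-dimethyl-2-(trifluoromethanesulfonyloxy)cyclohex-2-ene-1-carboxylate | COC(=O)[C@]1(C)CCCC(C)=C1OS(=O)(=O)C(F)(F)F | intermediate
6 | methyl (1R)-2-formyl-1,3-dimethylcyclohex-2-ene-1-carboxylate | COC(=O)[C@]1(C)CCCC(C)=C1C=O | intermediate
7 | 6-methylhept-5-en-2-one | CC(C)=CCCC(C)=O | starting material
8 | 2-methyl-2-(4-methylpent-3-en-1-yl)-1,3-dioxolane | CC(C)=CCCC1(C)OCCO1 | intermediate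
9 | (2E)-2-methyl-5-(2-methyl-1,3-dioxolan-2-yl)pent-2-en-1-ol | OC/C(C)=C/CCC1(C)OCCO1 | intermediate
10 | 2-[(3E)-5-chloro-4-methylpent-3-en-1-yl]-2-methyl-1,3-dioxolane | ClC/C(C)=C/CCC1(C)OCCO1 | intermediate
11 | [(2E)-2-methyl-5-(2-methyl-1,3-dioxolan-2-yl)pent-2-en-1-yl]barium chloride | Cl[Ba]C/C(C)=C/CCC1(C)OCCO1 | intermediate
12 | methyl (1R)-2-[(3E)-1-hydroxy-3-methyl-6-(2-methyl-1,3-dioxolan-2-yl)hex-3-en-1-yl]-1,3-dimethylcyclohex-2-ene-1-carboxylate (both carbinol epimers) | COC(=O)[C@]1(C)CCCC(C)=C1C(O)C/C(C)=C/CCC1(C)OCCO1 | intermediate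
13 | methyl (1R)-1,3-dimethyl-2-[(3E)-3-methyl-6-(2-methyl-1,3-dioxolan-2-yl)hex-3-enoyl]cyclohex-2-ene-1-carboxylate | COC(=O)[C@]1(C)CCCC(C)=C1C(=O)C/C(C)=C/CCC1(C)OCCO1 | intermediate
14 | methyl (1R)-2-[(1S,3E)-1-hydroxy-3-methyl-6-(2-methyl-1,3-dioxolan-2-yl)hex-3-en-1-yl]-1,3-dimethylcyclohex-2-ene-1-carboxylate | COC(=O)[C@]1(C)CCCC(C)=C1[C@@H](O)C/C(C)=C/CCC1(C)OCCO1 | intermediate
15 | potassium (1R)-2-[(1S,3E)-1-hydroxy-3-methyl-6-(2-methyl-1,3-dioxolan-2-yl)hex-3-en-1-yl]-1,3-dimethylcyclohex-2-ene-1-carboxylate | [K+].[O-]C(=O)[C@]1(C)CCCC(C)=C1[C@@H](O)C/C(C)=C/CCC1(C)OCCO1 | intermediate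
16 | dipotassium alkoxide carboxylate of 15 | [K+].[K+].[O-]C(=O)[C@]1(C)CCCC(C)=C1[C@@H]([O-])C/C(C)=C/CCC1(C)OCCO1 | intermediate
17 | dipotassium (1R,3R)-1,3-dimethyl-3-[(3S)-2-methyl-5-(2-methyl-1,3-dioxolan-2-yl)pent-1-en-3-yl]-2-[(Z)-oxidomethylidene]cyclohexane-1-carboxylate | [K+].[K+].[O-]C(=O)[C@]1(C)CCC[C@](C)([C@@H](CCC2(C)OCCO2)C(C)=C)/C1=C/[O-] | intermediate
18 | (1R,2R,3R)-2-formyl-1,3-dimethyl-3-[(3S)-2-methyl-5-(2-methyl-1,3-dioxolan-2-yl)pent-1-en-3-yl]cyclohexane-1-carboxylic acid | OC(=O)[C@]1(C)CCC[C@](C)([C@@H](CCC2(C)OCCO2)C(C)=C)[C@H]1C=O | intermediate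
19 | methyl (1R,2R,3R)-2-formyl-1,3-dimethyl-3-[(3S)-2-methyl-5-(2-methyl-1,3-dioxolan-2-yl)pent-1-en-3-yl]cyclohexane-1-carboxylate | COC(=O)[C@]1(C)CCC[C@](C)([C@@H](CCC2(C)OCCO2)C(C)=C)[C@H]1C=O | intermediate
20 | methyl (1R,2R,3R)-2-formyl-1,3-dimethyl-3-[(3S)-2-methyl-6-oxohept-1-en-3-yl]cyclohexane-1-carboxylate | COC(=O)[C@]1(C)CCC[C@](C)([C@@H](CCC(C)=O)C(C)=C)[C@H]1C=O | intermediate
21 | methyl 6α,8α-dihydroxy-13-oxo-14,15-dinorlabdan-18-oate | COC(=O)[C@]1(C)CCC[C@@]2(C)[C@H]1[C@@H](O)C[C@@](C)(O)[C@@H]2CCC(C)=O | intermediate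
22 | methyl 13-oxo-6α,8α-bis(triethylsilyloxy)-14,15-dinorlabdan-18-oate | COC(=O)[C@]1(C)CCC[C@@]2(C)[C@H]1[C@@H](O[Si](CC)(CC)CC)C[C@@](C)(O[Si](CC)(CC)CC)[C@@H]2CCC(C)=O | intermediate
23 | 15-ethyl 18-methyl (13E)-6α,8α-bis(triethylsilyloxy)labd-13-ene-15,18-dioate | COC(=O)[C@]1(C)CCC[C@@]2(C)[C@H]1[C@@H](O[Si](CC)(CC)CC)C[C@@](C)(O[Si](CC)(CC)CC)[C@@H]2CC/C(C)=C/C(=O)OCC | intermediate
24 | methyl (13E)-15-hydroxy-6α,8α-bis(triethylsilyloxy)labd-13-en-18-oate | COC(=O)[C@]1(C)CCC[C@@]2(C)[C@H]1[C@@H](O[Si](CC)(CC)CC)C[C@@](C)(O[Si](CC)(CC)CC)[C@@H]2CC/C(C)=C/CO | intermediate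
25 | methyl (13S,14S)-13,14-epoxy-15-hydroxy-6α,8α-bis(triethylsilyloxy)labdan-18-oate | COC(=O)[C@]1(C)CCC[C@@]2(C)[C@H]1[C@@H](O[Si](CC)(CC)CC)C[C@@](C)(O[Si](CC)(CC)CC)[C@@H]2CC[C@]3(C)O[C@H]3CO | intermediate
26 | methyl (13R,14S)-13-hydroperoxy-14,15-dihydroxy-6α,8α-bis(triethylsilyloxy)labdan-18-oate | COC(=O)[C@]1(C)CCC[C@@]2(C)[C@H]1[C@@H](O[Si](CC)(CC)CC)C[C@@](C)(O[Si](CC)(CC)CC)[C@@H]2CC[C@@](C)(OO)[C@@H](O)CO | intermediate
27 | methyl (13R)-13-hydroperoxy-14-oxo-6α,8α-bis(triethylsilyloxy)-15-norlabdan-18-oate | COC(=O)[C@]1(C)CCC[C@@]2(C)[C@H]1[C@@H](O[Si](CC)(CC)CC)C[C@@](C)(O[Si](CC)(CC)CC)[C@@H]2CC[C@](C)(C=O)OO | intermediate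
28 | methyl (13R)-13-[(2-methoxypropan-2-yl)peroxy]-14-oxo-6α,8α-bis(triethylsilyloxy)-15-norlabdan-18-oate | COC(=O)[C@]1(C)CCC[C@@]2(C)[C@H]1[C@@H](O[Si](CC)(CC)CC)C[C@@](C)(O[Si](CC)(CC)CC)[C@@H]2CC[C@](C)(C=O)OOC(C)(C)OC | intermediate
29 | 5-hydroxy-4-methylfuran-2(5H)-one | CC1=CC(=O)OC1O | starting material
30 | methyl (2Z)-3-methyl-4-oxobut-2-enoate | COC(=O)/C=C(/C)C=O | intermediate
31 | methyl (2Z)-5-(dimethoxyphosphoryl)-3-methyl-4-oxopent-2-enoate | COC(=O)/C=C(/C)C(=O)CP(=O)(OC)OC | intermediate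
32 | (13R,14E)-dienone ester: C18 methyl ester, 6α,8α-bis(triethylsilyloxy), C9 chain CH2CH2C(CH3)[OOC(CH3)2OCH3]CH=CHC(=O)C(CH3)=CHCO2CH3 with (Z)-enoate | COC(=O)[C@]1(C)CCC[C@@]2(C)[C@H]1[C@@H](O[Si](CC)(CC)CC)C[C@@](C)(O[Si](CC)(CC)CC)[C@@H]2CC[C@](C)(/C=C/C(=O)/C(C)=C\C(=O)OC)OOC(C)(C)OC | intermediate
33 | (13R,14E,16S)-γ-hydroxy (Z)-enoate from 32 (boron alkoxide before work-up) | COC(=O)[C@]1(C)CCC[C@@]2(C)[C@H]1[C@@H](O[Si](CC)(CC)CC)C[C@@](C)(O[Si](CC)(CC)CC)[C@@H]2CC[C@](C)(/C=C/[C@H](O)/C(C)=C\C(=O)OC)OOC(C)(C)OC | intermediate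
34 | bis(triethylsilyl) ether 2-methoxyprop-2-yl peroxide of the target | COC(=O)[C@]1(C)CCC[C@@]2(C)[C@H]1[C@@H](O[Si](CC)(CC)CC)C[C@@](C)(O[Si](CC)(CC)CC)[C@@H]2CC[C@](C)(/C=C/[C@@H]1OC(=O)C=C1C)OOC(C)(C)OC | intermediate
35 | target: methyl (13R,14E,16S)-6α,8α-dihydroxy-13-hydroperoxy ester, chain CH2CH2C(CH3)(OOH)CH=CH on C5 of 4-methylfuran-2(5H)-one | COC(=O)[C@]1(C)CCC[C@@]2(C)[C@H]1[C@@H](O)C[C@@](C)(O)[C@@H]2CC[C@](C)(/C=C/[C@@H]1OC(=O)C=C1C)OO | target

Total step count: 24. Longest linear sequence: 19 steps (steps 1–4, 8–19 and 22–24).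

Steps most likely to fail

Step 11. The potassium alkoxide may fragment (retro-allylation to the enal and an allyl anion) faster than it rearranges, the rearrangement may leak through a boat, or the enolate may be protonated on the wrong face, so that C9, C10 or C5 would be lost. The fallback closes ring B in the cationic sense and sets out from 14. PPTS in wet acetone would give the keto alcohol F1. SnCl4 (CH2Cl2, −78 °C) would ionise the allylic C6 hydroxyl, the C8=C9 alkene would add through C9 to C10 of the allyl cation (chair, anti addition), and the ketone would capture the C8 cation, giving the Δ5-alkene F2, with facial control then resting on C4 alone. Hydroboration–oxidation (BH3·SMe2, then NaBO3) from the α face, as in Δ5-steroids, would set 5α-H and 6α-OH and also reduce the ketone, giving the triol F3. Oxidation of the unhindered side-chain carbinol (catalytic Pr4N[RuO4], N-methylmorpholine N-oxide, 0 °C) would come back to the route at 21.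

Step 13. The C8 cation may lose a proton faster than the ketone oxygen captures it, or the Lewis acid may tie up the ketone, so that alkenes form instead of the 8α-alcohol.

Step 18. The oxygen on C8, although silylated, may open the activated epoxide intramolecularly (8,13-ether), or ionisation at the tertiary carbon may erode the inversion. The fallback introduces the hydroperoxide last by a Schenck ene reaction and sets out from 24. MsCl/Et3N and then LiBr would give the allylic bromide F4. AgOCOCF3-promoted γ-alkylation of 4-methyl-2-(trimethylsilyloxy)furan (CH2Cl2, −78 °C) would attach the lactone as the bis-silylated butenolide F5 (both C16 epimers). Aqueous HF in MeCN would give the diol butenolide F6. O2, tetraphenylporphyrin and light (CH2Cl2, 0 °C) would then give 35 together with its C13/C16 stereoisomers and the 14-hydroperoxide, to be separated by preparative HPLC.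

Further compounds

F1 | step 11 | methyl (1R)-2-[(1S,3E)-1-hydroxy-3-methyl-7-oxooct-3-en-1-yl]-1,3-dimethylcyclohex-2-ene-1-carboxylate | COC(=O)[C@]1(C)CCCC(C)=C1[C@@H](O)C/C(C)=C/CCC(C)=O
F2 | step 11 | methyl 8α-hydroxy-13-oxo-14,15-dinorlabd-5-en-18-oate | COC(=O)[C@]1(C)CCC[C@@]2(C)C1=CC[C@@](C)(O)[C@@H]2CCC(C)=O
F3 | step 11 | methyl 6α,8α,13-trihydroxy-14,15-dinorlabdan-18-oate (both C13 epimers) | COC(=O)[C@]1(C)CCC[C@@]2(C)[C@H]1[C@@H](O)C[C@@](C)(O)[C@@H]2CCC(C)O
F4 | step 18 | methyl (13E)-15-bromo-6α,8α-bis(triethylsilyloxy)labd-13-en-18-oate | COC(=O)[C@]1(C)CCC[C@@]2(C)[C@H]1[C@@H](O[Si](CC)(CC)CC)C[C@@](C)(O[Si](CC)(CC)CC)[C@@H]2CC/C(C)=C/CBr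
F5 | step 18 | (13E)-butenolide bis(triethylsilyl) ether, chain CH2CH2C(CH3)=CHCH2 on C5 of 4-methylfuran-2(5H)-one (both C16 epimers) | COC(=O)[C@]1(C)CCC[C@@]2(C)[C@H]1[C@@H](O[Si](CC)(CC)CC)C[C@@](C)(O[Si](CC)(CC)CC)[C@@H]2CC/C(C)=C/CC1OC(=O)C=C1C
F6 | step 18 | (13E)-6α,8α-dihydroxy butenolide, chain CH2CH2C(CH3)=CHCH2 on C5 of 4-methylfuran-2(5H)-one (both C16 epimers) | COC(=O)[C@]1(C)CCC[C@@]2(C)[C@H]1[C@@H](O)C[C@@](C)(O)[C@@H]2CC/C(C)=C/CC1OC(=O)C=C1C
A1 | direct plan | (−)-abietic acid | OC(=O)[C@]1(C)CCC[C@@]2(C)[C@H]1CC=C3C=C(C(C)C)CC[C@H]23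
A2 | direct plan | isopropyl 8α-hydroxy-14,15,16-trinorlabdan-13-oate 18,6α-lactone | O=C1[C@]2(C)CCC[C@@]3(C)[C@H]2[C@@H](O1)C[C@@](C)(O)[C@@H]3CCC(=O)OC(C)C
A3 | direct plan | (13E,16S)-6α,8α-dihydroxy butenolide, chain CH2CH2C(CH3)=CHCH2 on C5 of 4-methylfuran-2(5H)-one | COC(=O)[C@]1(C)CCC[C@@]2(C)[C@H]1[C@@H](O)C[C@@](C)(O)[C@@H]2CC/C(C)=C/C[C@@H]1OC(=O)C=C1C
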